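**Plan**

1. Retrosynthetic cuts, in order: the two methoxymethyl ethers; the C-3''=C-4'' double bond of the dimethylpyran ring D, traced to the C-4'' ketone of chromanone 15 (a temporary activating group); then ring D at two bonds together, O-1''–C-2' and C-3''–C-4''. This gives the ring-B 2-fluorobenzoate 11 and the three-atom unit LiCH2C(CH3)2OLi.
2. Enabling feature: in ring B, C-3' (which carries C-4'') lies between C-2' (pyran oxygen) and C-4' (free OH). An acyl carbon on C-3', ortho to a C-2'–F bond, makes C-4'' and C-2' a 1,3-dielectrophile, and only C-2' has a leaving group, so the pyran oxygen cannot end on C-4'.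
3. The same fluorine, together with the 4'-oxygen, makes H-3' the most acidic aryl hydrogen, so the ester carbon is put in by lithiation (step 5).
4. Further back: the prenyl group comes from Stille coupling at C-6, and isoflavan 7 from an isoflavone made from resorcinol and (2-fluoro-4-hydroxyphenyl)acetic acid.
5. Forward ring order: ring C is built on ring A as a pyranone (step 1) and reduced to the chroman (steps 3 and 4); ring D is closed last (step 8) and brought to the chromene level (steps 9 and 10).
6. Stereochemistry: the only stereocentre, C-3, is set in step 3 by catalyst-controlled asymmetric transfer hydrogenation with dynamic kinetic resolution, giving (3R,4R); the C-4 oxygen is removed in step 4 and no later step touches C-3.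

Key step: step 8

Remark on locants: isoflavan positions are O-1 to C-8a (ring A benzo, ring C pyran), ring B is C-1' to C-6', and ring D is O-1'', C-2''(CH3)2, C-3'', C-4''.
Remark on chemistry: chromanol 16 is assumed to form as both C-4'' epimers and is carried on as the mixture, because this centre becomes sp2 in step 10.

**Route**

Step 1
Reactants: 1 resorcinol, 2 (2-fluoro-4-hydroxyphenyl)acetic acid
Product: 4 3-(2-fluoro-4-hydroxyphenyl)-7-hydroxy-4H-chromen-4-one, via deoxybenzoin 3 (not isolated)
Conditions: BF3·OEt2, 90 °C; then DMF, MsCl, 70 °C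
Reagents that add atoms: N,N-dimethylformamide CN(C)C=O
Why: Friedel–Crafts acylation of resorcinol at C-4 should give deoxybenzoin 3, whose activated methylene is formylated by the Vilsmeier-type reagent from DMF and MsCl and closes onto the 2-hydroxyl with loss of dimethylamine (one-pot isoflavone synthesis); no stereocentre is formed.

Step 2
Reactants: 4 3-(2-fluoro-4-hydroxyphenyl)-7-hydroxy-4H-chromen-4-one
Product: 5 3-[2-fluoro-4-(methoxymethoxy)phenyl]-7-(methoxymethoxy)-4H-chromen-4-one
Conditions: MOMCl, iPr2NEt, DMF, 0 °C to rt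
Reagents that add atoms: chloromethyl methyl ether COCCl
Why: O-alkylation of both phenols gives acetals that withstand the later bases, and the 4'-acetal later cooperates with fluorine in directing the lithiation.

Step 3
Reactants: 5 3-[2-fluoro-4-(methoxymethoxy)phenyl]-7-(methoxymethoxy)-4H-chromen-4-one
Product: 6 (3R,4R)-3-[2-fluoro-4-(methoxymethoxy)phenyl]-7-(methoxymethoxy)chroman-4-ol (cis)
Conditions: RuCl[(R,R)-TsDPEN](p-cymene) (cat.), HCO2H/Et3N, EtOAc, 40 °C
Reagents that add atoms: none
Why: In this Noyori–Ikariya asymmetric transfer hydrogenation the ruthenium hydride should first reduce the C-2=C-3 bond, the isoflavanone then racemises at C-3 through its enol, and the (R,R)-catalyst reduces the (3R)-ketone faster from the face opposite the aryl group (dynamic kinetic resolution), so C-3 and C-4 are set together as the cis-(3R,4R) alcohol.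

Step 4
Reactants: 6 (3R,4R)-3-[2-fluoro-4-(methoxymethoxy)phenyl]-7-(methoxymethoxy)chroman-4-ol
Product: 7 (3R)-3-[2-fluoro-4-(methoxymethoxy)phenyl]-7-(methoxymethoxy)chroman
Conditions: H2 (1 atm), Pd/C, EtOH, AcOH (cat.), rt
Reagents that add atoms: none
Why: Hydrogenolysis of the benzylic C-4–O bond, activated by the para 7-oxygen, should remove the carbinol centre while C-3 is not involved and keeps its configuration.

Step 5
Reactants: 7 (3R)-3-[2-fluoro-4-(methoxymethoxy)phenyl]-7-(methoxymethoxy)chroman
Product: 8 methyl 2-fluoro-6-(methoxymethoxy)-3-[(3R)-7-(methoxymethoxy)chroman-3-yl]benzoate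
Conditions: LiTMP (from 2,2,6,6-tetramethylpiperidine, n-BuLi), THF, −78 °C; then ClCO2Me, −78 °C
Reagents that add atoms: methyl chloroformate COC(=O)Cl
Why: Directed ortho-metalation should take place at H-3', the only aryl hydrogen flanked by fluorine and an acetal oxygen, and the aryllithium is trapped by the chloroformate at −78 °C before lithium fluoride can be lost.

Step 6
Reactants: 8 methyl 2-fluoro-6-(methoxymethoxy)-3-[(3R)-7-(methoxymethoxy)chroman-3-yl]benzoate
Product: 9 methyl 3-[(3R)-6-bromo-7-(methoxymethoxy)chroman-3-yl]-2-fluoro-6-(methoxymethoxy)benzoate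
Conditions: NBS, DMF, 0 °C
Reagents that add atoms: N-bromosuccinimide O=C1CCC(=O)N1Br
Why: Electrophilic aromatic bromination should go to C-6, para to O-1 and ortho to the 7-oxygen on the doubly activated ring A, while ring B is deactivated by fluorine and the new ester.

Step 7
Reactants: 9 methyl 3-[(3R)-6-bromo-7-(methoxymethoxy)chroman-3-yl]-2-fluoro-6-(methoxymethoxy)benzoate, 10 tributyl(3-methylbut-2-en-1-yl)stannane
Product: 11 methyl 2-fluoro-6-(methoxymethoxy)-3-[(3R)-7-(methoxymethoxy)-6-(3-methylbut-2-en-1-yl)chroman-3-yl]benzoate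
Conditions: Pd(PPh3)4 (cat.), DMF, 100 °C
Reagents that add atoms: none
Why: In this Stille coupling zerovalent palladium inserts into the C-6–Br bond and the prenyl group is transferred from tin with bond formation at its unsubstituted terminus, which should give the linear prenyl arene.

Step 8
Reactants: 11 methyl 2-fluoro-6-(methoxymethoxy)-3-[(3R)-7-(methoxymethoxy)-6-(3-methylbut-2-en-1-yl)chroman-3-yl]benzoate, 12 1-chloro-2-methylpropan-2-ol
Product: 15 5-(methoxymethoxy)-8-[(3R)-7-(methoxymethoxy)-6-(3-methylbut-2-en-1-yl)chroman-3-yl]-2,2-dimethylchroman-4-one, via dilithio reagent 13 (not isolated), via keto alkoxide 14 (not isolated)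
Conditions: 12, n-BuLi, THF, −78 °C; LiC10H8 (lithium naphthalenide, 2 equiv), −78 °C; add 11, −78 to −40 °C; then DMPU, warm to 50 °C
Reagents that add atoms: none
Why: Proposed new method: the lithium alkoxide of 12 is reductively lithiated to the β-oxido organolithium 13 (persistent at −78 °C because oxide is no leaving group), whose carbanion adds to the ester carbonyl of 11 and, on warming, the tetrahedral adduct expels methoxide to give keto alkoxide 14 (bond C-3''–C-4''), any excess 13 being expected to have destroyed itself by β-elimination by then so that no second addition occurs. The new ketone is ortho to the C-2'–F bond and turns it into an SNAr site, so the tertiary alkoxide adds to C-2' through a carbonyl-stabilised Meisenheimer complex and fluoride leaves (bond O-1''–C-2'). The closest known reaction types are the addition of β-oxido organolithiums made from chlorohydrins to carbonyl electrophiles, the tandem C-acylation/SNAr of 2-fluorobenzoyl compounds with enolates that gives chromones, and the base-induced cyclisation of 2'-fluoro β-hydroxy ketones to chroman-4-ones. Ring D closes by intramolecular addition–elimination at the aromatic carbon in a six-membered (formally 6-exo) mode; no stereocentre is formed and C-3 of the isoflavan, which has no acidifying neighbour, is untouched. The step needs the pyran oxygen on C-2' and not C-4', which is secured because only C-2' carries a leaving group ortho to the carbonyl and O-4' is blocked as its acetal; it also needs ring closure to outrun retro-aldol cleavage of 14, which is reversible whereas loss of fluoride is not.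

Step 9
Reactants: 15 5-(methoxymethoxy)-8-[(3R)-7-(methoxymethoxy)-6-(3-methylbut-2-en-1-yl)chroman-3-yl]-2,2-dimethylchroman-4-one
Product: 16 5-(methoxymethoxy)-8-[(3R)-7-(methoxymethoxy)-6-(3-methylbut-2-en-1-yl)chroman-3-yl]-2,2-dimethylchroman-4-ol (both C-4'' epimers)
Conditions: NaBH4, MeOH/THF, 0 °C
Reagents that add atoms: none
Why: Hydride reduction of the aryl ketone; the new C-4'' carbinol centre is formed without control and is removed in the next step.

Step 10
Reactants: 16 5-(methoxymethoxy)-8-[(3R)-7-(methoxymethoxy)-6-(3-methylbut-2-en-1-yl)chroman-3-yl]-2,2-dimethylchroman-4-ol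
Product: 17 (3R)-7-(methoxymethoxy)-3-[5-(methoxymethoxy)-2,2-dimethyl-2H-chromen-8-yl]-6-(3-methylbut-2-en-1-yl)chroman
Conditions: MsCl, Et3N, CH2Cl2, 0 °C to rt
Reagents that add atoms: none
Why: Mesylation of the benzylic alcohol followed by elimination (ionisation assisted by the two ortho ring oxygens, then loss of H-3'') should give the styrene-type C-3''=C-4'' bond under non-acidic conditions that spare the acetals and the prenyl group.

Step 11
Reactants: 17 (3R)-7-(methoxymethoxy)-3-[5-(methoxymethoxy)-2,2-dimethyl-2H-chromen-8-yl]-6-(3-methylbut-2-en-1-yl)chroman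
Product: 18 (3R)-3-(5-hydroxy-2,2-dimethyl-2H-chromen-8-yl)-6-(3-methylbut-2-en-1-yl)chroman-7-ol (target)
Conditions: HCl (aq., dilute), MeOH, rt
Reagents that add atoms: none
Why: Acid-catalysed acetal exchange with methanol removes both methoxymethyl ethers, and the mild conditions should keep the prenyl chain from adding to the liberated ortho phenol.

**Compound list**

1 | resorcinol | Oc1cccc(O)c1 | starting material
2 | (2-fluoro-4-hydroxyphenyl)acetic acid | OC(=O)Cc1ccc(O)cc1F | starting material
3 | 1-(2,4-dihydroxyphenyl)-2-(2-fluoro-4-hydroxyphenyl)ethan-1-one (deoxybenzoin, not isolated) | O=C(Cc1ccc(O)cc1F)c1ccc(O)cc1O | intermediate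
4 | 3-(2-fluoro-4-hydroxyphenyl)-7-hydroxy-4H-chromen-4-one | O=c1c(-c2ccc(O)cc2F)coc2cc(O)ccc12 | intermediate
5 | 3-[2-fluoro-4-(methoxymethoxy)phenyl]-7-(methoxymethoxy)-4H-chromen-4-one | COCOc1ccc(-c2coc3cc(OCOC)ccc3c2=O)c(F)c1 | intermediate
6 | (3R,4R)-3-[2-fluoro-4-(methoxymethoxy)phenyl]-7-(methoxymethoxy)chroman-4-ol | COCOc1ccc2c(c1)OC[C@@H](c1ccc(OCOC)cc1F)[C@H]2O | intermediate
7 | (3R)-3-[2-fluoro-4-(methoxymethoxy)phenyl]-7-(methoxymethoxy)chroman | COCOc1ccc2c(c1)OC[C@@H](c1ccc(OCOC)cc1F)C2 | intermediate
8 | methyl 2-fluoro-6-(methoxymethoxy)-3-[(3R)-7-(methoxymethoxy)chroman-3-yl]benzoate | COCOc1ccc2c(c1)OC[C@@H](c1ccc(OCOC)c(C(=O)OC)c1F)C2 | intermediate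
9 | methyl 3-[(3R)-6-bromo-7-(methoxymethoxy)chroman-3-yl]-2-fluoro-6-(methoxymethoxy)benzoate | Brc1cc2c(cc1OCOC)OC[C@@H](c1ccc(OCOC)c(C(=O)OC)c1F)C2 | intermediate
10 | tributyl(3-methylbut-2-en-1-yl)stannane | CC(C)=CC[Sn](CCCC)(CCCC)CCCC | starting material
11 | methyl 2-fluoro-6-(methoxymethoxy)-3-[(3R)-7-(methoxymethoxy)-6-(3-methylbut-2-en-1-yl)chroman-3-yl]benzoate | CC(C)=CCc1cc2c(cc1OCOC)OC[C@@H](c1ccc(OCOC)c(C(=O)OC)c1F)C2 | intermediate
12 | 1-chloro-2-methylpropan-2-ol | CC(C)(O)CCl | starting material
13 | lithium 1-lithio-2-methylpropan-2-olate (not isolated) | [Li]CC(C)(C)O[Li] | intermediate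
14 | lithium alkoxide of 1-{2-fluoro-6-(methoxymethoxy)-3-[(3R)-7-(methoxymethoxy)-6-(3-methylbut-2-en-1-yl)chroman-3-yl]phenyl}-3-hydroxy-3-methylbutan-1-one (not isolated) | CC(C)=CCc1cc2c(cc1OCOC)OC[C@@H](c1ccc(OCOC)c(C(=O)CC(C)(C)O[Li])c1F)C2 | intermediate
15 | 5-(methoxymethoxy)-8-[(3R)-7-(methoxymethoxy)-6-(3-methylbut-2-en-1-yl)chroman-3-yl]-2,2-dimethylchroman-4-one | CC(C)=CCc1cc2c(cc1OCOC)OC[C@@H](c1ccc(OCOC)c3c1OC(C)(C)CC3=O)C2 | intermediate
16 | 5-(methoxymethoxy)-8-[(3R)-7-(methoxymethoxy)-6-(3-methylbut-2-en-1-yl)chroman-3-yl]-2,2-dimethylchroman-4-ol (both C-4'' epimers) | CC(C)=CCc1cc2c(cc1OCOC)OC[C@@H](c1ccc(OCOC)c3c1OC(C)(C)CC3O)C2 | intermediate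
17 | (3R)-7-(methoxymethoxy)-3-[5-(methoxymethoxy)-2,2-dimethyl-2H-chromen-8-yl]-6-(3-methylbut-2-en-1-yl)chroman | CC(C)=CCc1cc2c(cc1OCOC)OC[C@@H](c1ccc(OCOC)c3c1OC(C)(C)C=C3)C2 | intermediate
18 | (3R)-3-(5-hydroxy-2,2-dimethyl-2H-chromen-8-yl)-6-(3-methylbut-2-en-1-yl)chroman-7-ol | CC(C)=CCc1cc2c(cc1O)OC[C@@H](c1ccc(O)c3c1OC(C)(C)C=C3)C2 | target

**Step count and risks**

Total step count: 11. Longest linear sequence: 11 steps (from 1 and 2 to 18).

Steps most likely to fail:

Step 8 (proposed new method). Keto alkoxide 14 may undergo retro-aldol cleavage to the aryl methyl ketone and acetone faster than it cyclises. A second organolithium addition to the ketone is possible. Addition to the doubly ortho-substituted ester may also be too slow at the temperature at which reagent 13 survives. The fallback uses known chemistry and forms the same two bonds. It sets out from 11, which is saponified (LiOH, THF/H2O) to 2-fluoro-6-(methoxymethoxy)-3-[(3R)-7-(methoxymethoxy)-6-(3-methylbut-2-en-1-yl)chroman-3-yl]benzoic acid F1. The acid is activated with 1,1'-carbonyldiimidazole and treated with the lithium enolate of acetone (LiN(SiMe3)2, THF, −78 °C to reflux). C-acylation followed by SNAr of the diketone enolate oxygen at C-2' should give 5-(methoxymethoxy)-8-[(3R)-7-(methoxymethoxy)-6-(3-methylbut-2-en-1-yl)chroman-3-yl]-2-methyl-4H-chromen-4-one F2. Conjugate addition of a methyl cuprate (MeMgBr, CuBr·SMe2, Me3SiCl, THF, −40 °C, then aqueous acid work-up) creates the gem-dimethyl carbon and returns to the route at 15.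

Step 4. Acid-promoted dehydration of 6 to the isoflav-3-ene followed by unselective hydrogenation would erode the configuration at C-3, and the hydrogenolysis may stall. The fallback sets out from 6, which is converted (NaH, CS2, MeI) into O-{(3R,4R)-3-[2-fluoro-4-(methoxymethoxy)phenyl]-7-(methoxymethoxy)chroman-4-yl} S-methyl carbonodithioate F3. Barton–McCombie reduction (Bu3SnH, AIBN, toluene, 80 °C) passes through a radical at C-4 only and comes back at 7.

Step 7. Allyl transposition during transmetalation would give the 1,1-dimethylallyl isomer, and slow oxidative addition into the electron-rich, ortho-alkoxy C–Br bond may allow protodebromination. The fallback sets out from 9, which is coupled with allyltributylstannane (Pd(PPh3)4, DMF), where no regiochemical question arises, to give methyl 3-[(3R)-6-allyl-7-(methoxymethoxy)chroman-3-yl]-2-fluoro-6-(methoxymethoxy)benzoate F4. Cross-metathesis with 2-methylbut-2-ene (second-generation Grubbs catalyst, RuCl2(=CHPh)(H2IMes)(PCy3), CH2Cl2, 40 °C) comes back at 11.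

**Further compounds**

F1 | step 8 | 2-fluoro-6-(methoxymethoxy)-3-[(3R)-7-(methoxymethoxy)-6-(3-methylbut-2-en-1-yl)chroman-3-yl]benzoic acid | CC(C)=CCc1cc2c(cc1OCOC)OC[C@@H](c1ccc(OCOC)c(C(=O)O)c1F)C2
F2 | step 8 | 5-(methoxymethoxy)-8-[(3R)-7-(methoxymethoxy)-6-(3-methylbut-2-en-1-yl)chroman-3-yl]-2-methyl-4H-chromen-4-one | CC(C)=CCc1cc2c(cc1OCOC)OC[C@@H](c1ccc(OCOC)c3c1oc(C)cc3=O)C2
F3 | step 4 | O-{(3R,4R)-3-[2-fluoro-4-(methoxymethoxy)phenyl]-7-(methoxymethoxy)chroman-4-yl} S-methyl carbonodithioate | COCOc1ccc2c(c1)OC[C@@H](c1ccc(OCOC)cc1F)[C@H]2OC(=S)SC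
F4 | step 7 | methyl 3-[(3R)-6-allyl-7-(methoxymethoxy)chroman-3-yl]-2-fluoro-6-(methoxymethoxy)benzoate | C=CCc1cc2c(cc1OCOC)OC[C@@H](c1ccc(OCOC)c(C(=O)OC)c1F)C2
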